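**Plan**
- Carotenoid numbering is used, with primed locants on the cyclohexene end (C1′ = CMe2, C2′ and C3′ = CH2, C4′=C5′(CH3), C6′ = stereocentre); the target is (5R,6S,6′R)-5,6-epoxy-5,6-dihydro-β,ε-carotene.
- Cuts, in retrosynthetic order: C11=C12 (Wittig, C25 ylide + epoxy C15 aldehyde), C11′=C12′ (Wittig, C15 ylide + C10 dialdehyde), C7=C8 and C7′=C8′ (Horner–Wadsworth–Emmons, C5 phosphonate), then C2′–C3′ inside the cyclohexene ring.
- Enabling feature: C3′ is the allylic CH2 of the C3′–C4′=C5′(CH3) unit and C5′ lies 1,4 to C2′ across the six-membered ring. A 6-vinyl δ-lactone tying C5′ (through O) to a carboxyl carbon on C2′ is therefore the precursor of an alicyclic Ireland–Claisen rearrangement that turns the lactone into the carbocycle; the carboxyl helper leaves by Barton decarboxylation.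
- Forward: the cyclohexene ring is made first (auxiliary alkylation, lactone, [3,3] closure) and its chain grown C10 → C15 → C25; separately the oxirane is installed on the intact β-ring and that chain grown to C15; the halves are joined last.
- Stereochemistry: C6′ comes from an Evans alkylation and is carried unchanged through the ring closure (the carbinol centre made on the way is used as an epimer mixture because it becomes sp2). C5/C6 come from Sharpless epoxidation of β-cyclogeraniol with D-(−)-diethyl tartrate. E-alkenes come from stabilised olefinations plus equilibration.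

Key step: step 7

**Step 1**
Reactants: 1 3,3-dimethylpent-4-enoic acid; 2 (R)-4-benzyloxazolidin-2-one
Product: 4 (R)-4-benzyl-3-(3,3-dimethylpent-4-enoyl)oxazolidin-2-one, via mixed pivalic anhydride 3 (not isolated)
Conditions: t-BuCOCl, Et3N, THF, −20 °C; then 2, LiCl, −20 °C to rt
Reagents that add atoms: none
Why: N-acylation of the oxazolidinone through the mixed pivalic anhydride (LiCl-assisted acyl transfer) is the standard entry to an auxiliary-bound enolate precursor and forms no stereocentre.

**Step 2**
Reactants: 4 (R)-4-benzyl-3-(3,3-dimethylpent-4-enoyl)oxazolidin-2-one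
Product: 6 (R)-4-benzyl-3-[(S)-2-[(benzyloxy)methyl]-3,3-dimethylpent-4-enoyl]oxazolidin-2-one, via chlorotitanium Z-enolate 5 (not isolated)
Conditions: TiCl4, i-Pr2NEt, CH2Cl2, 0 °C; then BnOCH2Cl, 0 °C; aq NH4Cl
Reagents that add atoms: benzyl chloromethyl ether, ClCOCc1ccccc1
Why: Evans alkylation, in which the chelated Z-titanium enolate is attacked by the benzyloxymethyl electrophile on the face opposite the benzyl group of the (R)-auxiliary, should set the (S) centre that becomes C6′ (R) of the ring.

**Step 3**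
Reactants: 6 (R)-4-benzyl-3-[(S)-2-[(benzyloxy)methyl]-3,3-dimethylpent-4-enoyl]oxazolidin-2-one
Product: 9 (S)-3-[(benzyloxy)methyl]-4,4-dimethyloxan-2-one, via B-alkyl-9-borabicyclononane 7 (not isolated), via hydroxy acid 8 (not isolated)
Conditions: 9-BBN, THF, 0 °C to rt; then LiOH, H2O2, THF/H2O, 0 °C to rt; then 1 M HCl; PPTS (cat.), PhMe, 50 °C
Reagents that add atoms: hydrogen peroxide, OO
Why: anti-Markovnikov hydroboration–oxidation of the terminal alkene and hydroperoxide cleavage of the imide give the δ-hydroxy acid, which should lactonise readily (gem-dimethyl effect) with the α-stereocentre untouched and the auxiliary recovered.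

**Step 4**
Reactants: 9 (S)-3-[(benzyloxy)methyl]-4,4-dimethyloxan-2-one
Product: 10 (S)-3-[(benzyloxy)methyl]-6-hydroxy-4,4-dimethylhexan-2-one (open form of the cyclic hemiketal)
Conditions: MeLi (1.1 equiv), THF, −78 °C; aq NH4Cl at −78 °C
Reagents that add atoms: methyllithium, [Li]C
Why: mono-addition of an alkyllithium to a δ-lactone stops at the tetrahedral lithium lactolate at low temperature, so the methyl ketone (lactol) should form without over-addition or epimerisation of the hindered α-centre.

**Step 5**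
Reactants: 10 (S)-3-[(benzyloxy)methyl]-6-hydroxy-4,4-dimethylhexan-2-one
Product: 11 (4S)-4-[(benzyloxy)methyl]-3,5,5-trimethylhept-1-ene-3,7-diol (both C3 epimers)
Conditions: CH2=CHMgBr (4 equiv), LaCl3·2LiCl (1 equiv), THF, −40 to 0 °C; aq NH4Cl
Reagents that add atoms: vinylmagnesium bromide, C=C[Mg]Br
Why: Lewis-acid-assisted Grignard 1,2-addition to the ketone form of the lactol should give the tertiary allylic alcohol with enolisation suppressed; the new carbinol centre forms as a mixture and needs no control because it becomes sp2 in step 7.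

**Step 6**
Reactants: 11 (4S)-4-[(benzyloxy)methyl]-3,5,5-trimethylhept-1-ene-3,7-diol
Product: 12 (5S)-5-[(benzyloxy)methyl]-6-ethenyl-4,4,6-trimethyloxan-2-one (both C6 epimers)
Conditions: TEMPO (20 mol %), PhI(OAc)2 (2.5 equiv), CH2Cl2, rt
Reagents that add atoms: none
Why: oxoammonium-mediated oxidative lactonisation of a 1,5-diol, in which only the primary alcohol is oxidised, the aldehyde is trapped by the tertiary hydroxyl as a six-membered lactol and this is oxidised on to the δ-lactone.

**Step 7**
Reactants: 12 (5S)-5-[(benzyloxy)methyl]-6-ethenyl-4,4,6-trimethyloxan-2-one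
Product: 15 (5S)-5-[(benzyloxy)methyl]-4,6,6-trimethylcyclohex-3-ene-1-carboxylic acid (both C1 epimers), via silyl ketene acetal 13 (not isolated), via silyl ester 14 (not isolated)
Conditions: LiN(i-Pr)2 (1.3 equiv), THF, −78 °C; TBSCl, HMPA, −78 °C to rt; then PhMe, 110 °C; then 1 M HCl, THF, rt
Reagents that add atoms: none
Why: LiN(i-Pr)2 removes one of the only α-protons of 12 (the oxanone C3 methylene, future C2′) and O-silylation gives the cyclic silyl ketene acetal 13, which on heating undergoes a suprafacial [3,3]-sigmatropic shift that forms the C2′–C3′ bond as the ring C–O bond breaks, giving silyl ester 14 and, after hydrolysis, acid 15. The closest known reaction type is the Ireland–Claisen rearrangement of lactone silyl ketene acetals that carry an alkenyl group on the carbinol carbon (alicyclic Claisen rearrangement, as in the dioxanone-to-dihydropyran variant). The cyclohexene closes through a boat-like six-centre transition state bridged by C1′ and C6′ (a bicyclo[2.2.2]octane-like array), the only geometry the cyclic ketene acetal allows, so the lactone is converted into the carbocycle with the alkene delivered inside the ring at C4′=C5′. The one new stereocentre, the carboxyl-bearing C2′, is fixed by suprafacial transfer from the carbinol carbon of 12, so each carbinol epimer gives one C2′ epimer and this centre is erased in step 8, whereas C6′ is neither acidic nor part of the pericyclic array and is carried through unchanged. The step needs O- over C-silylation (TBSCl/HMPA), [3,3] shift over ionisation or elimination of the tertiary allylic ester (neutral, non-polar thermolysis) and the alkene at C4′=C5′ and not C5′=C6′, which the allylic transposition enforces because no acid or base that could move the alkene is present. Both carbinol epimers can place the vinyl group in the flagpole position of the boat, so the epimer mixture from step 5 should funnel into the one ring skeleton.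

**Step 8**
Reactants: 15 (5S)-5-[(benzyloxy)methyl]-4,6,6-trimethylcyclohex-3-ene-1-carboxylic acid
Product: 17 ({[(1R)-2,6,6-trimethylcyclohex-2-en-1-yl]methoxy}methyl)benzene, via Barton ester 16 (not isolated)
Conditions: N-hydroxypyridine-2-thione, DCC, DMAP (cat.), CH2Cl2, 0 °C to rt, dark; then t-BuSH, PhH, hν (tungsten lamp), rt
Reagents that add atoms: none
Why: Barton reductive decarboxylation, in which the thiohydroxamate ester fragments to CO2 and the secondary C2′ radical that abstracts hydrogen from the thiol, removes the helper carboxyl and its temporary stereocentre so that both epimers of 15 converge on one compound.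

**Step 9**
Reactants: 17 ({[(1R)-2,6,6-trimethylcyclohex-2-en-1-yl]methoxy}methyl)benzene
Product: 18 [(1R)-2,6,6-trimethylcyclohex-2-en-1-yl]methanol ((R)-α-cyclogeraniol)
Conditions: Li, NH3 (l), THF, −78 °C; then NH4Cl
Reagents that add atoms: none
Why: dissolving-metal cleavage of the benzyl ether leaves the isolated trisubstituted alkene intact, which hydrogenolysis would not.

**Step 10**
Reactants: 18 [(1R)-2,6,6-trimethylcyclohex-2-en-1-yl]methanol
Product: 19 (1R)-2,6,6-trimethylcyclohex-2-ene-1-carbaldehyde ((R)-α-cyclocitral)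
Conditions: Dess–Martin periodinane, NaHCO3, CH2Cl2, 0 °C; used at once
Reagents that add atoms: none
Why: buffered, non-basic Dess–Martin oxidation should give the β,γ-unsaturated aldehyde without enolisation, keeping the C6′ configuration and the deconjugated alkene.

**Step 11**
Reactants: 19 (1R)-2,6,6-trimethylcyclohex-2-ene-1-carbaldehyde; 20 triethyl (E)-3-methyl-4-phosphonocrotonate
Product: 22 ethyl (2E,4E)-3-methyl-5-[(1R)-2,6,6-trimethylcyclohex-2-en-1-yl]penta-2,4-dienoate, via lithium phosphonate anion 21 (not isolated)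
Conditions: 20, LiN(SiMe3)2, THF/DMPU, −78 °C; then 19, −78 to 0 °C
Reagents that add atoms: none
Why: Horner–Wadsworth–Emmons olefination with the vinylogous C5 phosphonate should build the E C7′=C8′ bond, the weakly basic stabilised lithium anion adding to the aldehyde at low temperature faster than it deprotonates the hindered α-CH, with any 2Z isomer removed by chromatography.

**Step 12**
Reactants: 22 ethyl (2E,4E)-3-methyl-5-[(1R)-2,6,6-trimethylcyclohex-2-en-1-yl]penta-2,4-dienoate
Product: 23 (2E,4E)-3-methyl-5-[(1R)-2,6,6-trimethylcyclohex-2-en-1-yl]penta-2,4-dien-1-ol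
Conditions: i-Bu2AlH (2.5 equiv), CH2Cl2, −78 °C; aq potassium sodium tartrate work-up
Reagents that add atoms: none
Why: 1,2-reduction of the dienoate ester by i-Bu2AlH at low temperature gives the allylic alcohol without touching the alkenes or the stereocentre.

**Step 13**
Reactants: 23 (2E,4E)-3-methyl-5-[(1R)-2,6,6-trimethylcyclohex-2-en-1-yl]penta-2,4-dien-1-ol
Product: 24 [(2E,4E)-3-methyl-5-[(1R)-2,6,6-trimethylcyclohex-2-en-1-yl]penta-2,4-dien-1-yl]triphenylphosphonium bromide
Conditions: PPh3·HBr, MeOH, rt
Reagents that add atoms: triphenylphosphine hydrobromide, [Br-].[PH+](c1ccccc1)(c1ccccc1)c1ccccc1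
Why: the dienyl alcohol ionises under PPh3·HBr and the phosphine traps the cation at the primary terminus, the standard preparation of carotenoid Wittig salts, under conditions mild enough to leave the isolated ring alkene in place.

**Step 14**
Reactants: 24 C15 phosphonium bromide; 25 (2E,4E,6E)-2,7-dimethylocta-2,4,6-trienedial
Product: 27 (2E,4E,6E,8E,10E,12E)-2,7,11-trimethyl-13-[(1R)-2,6,6-trimethylcyclohex-2-en-1-yl]trideca-2,4,6,8,10,12-hexaenal, via C15 phosphonium ylide 26 (not isolated)
Conditions: 25 (3 equiv), NaOMe, MeOH/CH2Cl2, 0 °C to rt; then I2 (cat.), PhH, rt, daylight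
Reagents that add atoms: none
Why: Wittig olefination of one formyl group of the symmetrical dialdehyde (used in excess to favour mono-reaction) forms C11′=C12′, and iodine-catalysed equilibration should convert the Z isomer into the all-E C25 aldehyde.

**Step 15**
Reactants: 27 C25 aldehyde
Product: 28 (2E,4E,6E,8E,10E,12E)-2,7,11-trimethyl-13-[(1R)-2,6,6-trimethylcyclohex-2-en-1-yl]trideca-2,4,6,8,10,12-hexaen-1-ol
Conditions: NaBH4, MeOH/THF, 0 °C
Reagents that add atoms: none
Why: borohydride 1,2-reduction of the polyenal gives the allylic alcohol chemoselectively.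

**Step 16**
Reactants: 28 C25 alcohol
Product: 29 [(2E,4E,6E,8E,10E,12E)-2,7,11-trimethyl-13-[(1R)-2,6,6-trimethylcyclohex-2-en-1-yl]trideca-2,4,6,8,10,12-hexaen-1-yl]triphenylphosphonium bromide
Conditions: PPh3·HBr, MeOH/CH2Cl2, rt
Reagents that add atoms: triphenylphosphine hydrobromide, [Br-].[PH+](c1ccccc1)(c1ccccc1)c1ccccc1
Why: as in step 13, the polyenyl alcohol ionises readily and the phosphine captures the cation at the primary carbon to give the Wittig salt.

**Step 17**
Reactants: 30 2,6,6-trimethylcyclohex-1-ene-1-carbaldehyde (β-cyclocitral)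
Product: 31 (2,6,6-trimethylcyclohex-1-en-1-yl)methanol (β-cyclogeraniol)
Conditions: NaBH4, MeOH, 0 °C
Reagents that add atoms: none
Why: borohydride 1,2-reduction of the hindered enal gives the allylic alcohol needed for directed epoxidation.

**Step 18**
Reactants: 31 (2,6,6-trimethylcyclohex-1-en-1-yl)methanol
Product: 32 [(1R,6R)-2,2,6-trimethyl-7-oxabicyclo[4.1.0]heptan-1-yl]methanol
Conditions: Ti(OiPr)4 (10 mol %), D-(−)-diethyl tartrate (12 mol %), t-BuOOH, 4 Å molecular sieves, CH2Cl2, −20 °C
Reagents that add atoms: tert-butyl hydroperoxide, CC(C)(C)OO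
Why: Sharpless asymmetric epoxidation sets both oxirane centres in one syn oxygen transfer, and the D-(−) tartrate should deliver oxygen to the face opposite to that attacked in geraniol with the L-(+) ester (same substitution pattern about the allylic alcohol), giving the (1R,6R) epoxy alcohol that corresponds to the (5R,6S) oxirane of the target.

**Step 19**
Reactants: 32 [(1R,6R)-2,2,6-trimethyl-7-oxabicyclo[4.1.0]heptan-1-yl]methanol
Product: 33 (1S,6R)-2,2,6-trimethyl-7-oxabicyclo[4.1.0]heptane-1-carbaldehyde
Conditions: Dess–Martin periodinane, NaHCO3, CH2Cl2, 0 °C to rt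
Reagents that add atoms: none
Why: buffered Dess–Martin oxidation gives the epoxy aldehyde, which has no α-hydrogen and so cannot epimerise, without acid that would open the oxirane.

**Step 20**
Reactants: 33 (1S,6R)-2,2,6-trimethyl-7-oxabicyclo[4.1.0]heptane-1-carbaldehyde; 20 triethyl (E)-3-methyl-4-phosphonocrotonate
Product: 35 ethyl (2E,4E)-3-methyl-5-[(1S,6R)-2,2,6-trimethyl-7-oxabicyclo[4.1.0]heptan-1-yl]penta-2,4-dienoate, via sodium phosphonate anion 34 (not isolated)
Conditions: 20, NaH, THF, 0 °C; then 33, 0 °C to rt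
Reagents that add atoms: none
Why: Horner–Wadsworth–Emmons olefination in which, because aldehyde 33 has no α-hydrogen, the more reactive sodium phosphonate anion made with NaH can be used up to rt to overcome the hindrance of the fully substituted formyl-bearing carbon; the oxirane tolerates the basic medium and the E C7=C8 bond should form with the C9 methyl group in place, any 2Z isomer being removed by chromatography.

**Step 21**
Reactants: 35 epoxy C15 ester
Product: 36 (2E,4E)-3-methyl-5-[(1S,6R)-2,2,6-trimethyl-7-oxabicyclo[4.1.0]heptan-1-yl]penta-2,4-dien-1-ol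
Conditions: i-Bu2AlH (2.5 equiv), CH2Cl2, −78 °C; aq potassium sodium tartrate work-up
Reagents that add atoms: none
Why: low-temperature 1,2-reduction of the ester by i-Bu2AlH should leave the fully substituted, hindered oxirane untouched.

**Step 22**
Reactants: 36 epoxy C15 alcohol
Product: 37 (2E,4E)-3-methyl-5-[(1S,6R)-2,2,6-trimethyl-7-oxabicyclo[4.1.0]heptan-1-yl]penta-2,4-dienal
Conditions: activated MnO2, CH2Cl2, rt
Reagents that add atoms: none
Why: neutral, heterogeneous MnO2 oxidation of the dienylic alcohol gives the conjugated aldehyde without acid-induced rearrangement of the vinyl oxirane.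

**Step 23**
Reactants: 29 C25 phosphonium bromide; 37 epoxy C15 aldehyde
Product: 39 (5R,6S,6′R)-5,6-epoxy-5,6-dihydro-β,ε-carotene, via C25 phosphonium ylide 38 (not isolated)
Conditions: NaOMe (1.05 equiv), MeOH/CH2Cl2, −10 °C to rt, dark, argon; then heptane, 80 °C, argon; crystallisation
Reagents that add atoms: none
Why: Wittig reaction forms C11=C12 with the ylide placed on the half that has no oxirane (an ylide conjugated to the oxirane could open it), and the sterically strained 11Z isomer should equilibrate thermally to the all-E polyene without acid or iodine that would rearrange the epoxide.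

**Compound list**
1 | 3,3-dimethylpent-4-enoic acid | C=CC(C)(C)CC(=O)O | starting material
2 | (R)-4-benzyloxazolidin-2-one | O=C1N[C@H](Cc2ccccc2)CO1 | starting material
3 | 3,3-dimethylpent-4-enoic pivalic anhydride | C=CC(C)(C)CC(=O)OC(=O)C(C)(C)C | intermediate (not isolated)
4 | (R)-4-benzyl-3-(3,3-dimethylpent-4-enoyl)oxazolidin-2-one | C=CC(C)(C)CC(=O)N1[C@H](Cc2ccccc2)COC1=O | intermediate
5 | chlorotitanium Z-enolate of 4 | C=CC(C)(C)/C=C(\O[Ti](Cl)(Cl)Cl)N1[C@H](Cc2ccccc2)COC1=O | intermediate (not isolated)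
6 | (R)-4-benzyl-3-[(S)-2-[(benzyloxy)methyl]-3,3-dimethylpent-4-enoyl]oxazolidin-2-one | C=CC(C)(C)[C@@H](COCc1ccccc1)C(=O)N1[C@H](Cc2ccccc2)COC1=O | intermediate
7 | B-alkyl-9-borabicyclo[3.3.1]nonane from 6 (boron on the terminal carbon) | C1CCC2CCCC1B2CCC(C)(C)[C@@H](COCc1ccccc1)C(=O)N1[C@H](Cc2ccccc2)COC1=O | intermediate (not isolated)
8 | (S)-2-[(benzyloxy)methyl]-5-hydroxy-3,3-dimethylpentanoic acid | OCCC(C)(C)[C@@H](COCc1ccccc1)C(=O)O | intermediate (not isolated)
9 | (S)-3-[(benzyloxy)methyl]-4,4-dimethyloxan-2-one | O=C1OCCC(C)(C)[C@H]1COCc1ccccc1 | intermediate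
10 | (S)-3-[(benzyloxy)methyl]-6-hydroxy-4,4-dimethylhexan-2-one (open form of the lactol) | CC(=O)[C@H](COCc1ccccc1)C(C)(C)CCO | intermediate
11 | (4S)-4-[(benzyloxy)methyl]-3,5,5-trimethylhept-1-ene-3,7-diol (C3 epimers) | C=CC(C)(O)[C@H](COCc1ccccc1)C(C)(C)CCO | intermediate
12 | (5S)-5-[(benzyloxy)methyl]-6-ethenyl-4,4,6-trimethyloxan-2-one (C6 epimers) | O=C1CC(C)(C)[C@@H](COCc2ccccc2)C(C)(C=C)O1 | intermediate
13 | (3S)-3-[(benzyloxy)methyl]-6-[(tert-butyldimethylsilyl)oxy]-2-ethenyl-2,4,4-trimethyl-3,4-dihydro-2H-pyran | CC(C)(C)[Si](C)(C)OC1=CC(C)(C)[C@@H](COCc2ccccc2)C(C)(C=C)O1 | intermediate (not isolated)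
14 | tert-butyldimethylsilyl (5S)-5-[(benzyloxy)methyl]-4,6,6-trimethylcyclohex-3-ene-1-carboxylate | CC(C)(C)[Si](C)(C)OC(=O)C1CC=C(C)[C@H](COCc2ccccc2)C1(C)C | intermediate (not isolated)
15 | (5S)-5-[(benzyloxy)methyl]-4,6,6-trimethylcyclohex-3-ene-1-carboxylic acid (C1 epimers) | OC(=O)C1CC=C(C)[C@H](COCc2ccccc2)C1(C)C | intermediate
16 | 2-thioxopyridin-1(2H)-yl (5S)-5-[(benzyloxy)methyl]-4,6,6-trimethylcyclohex-3-ene-1-carboxylate | S=c1ccccn1OC(=O)C1CC=C(C)[C@H](COCc2ccccc2)C1(C)C | intermediate (not isolated)
17 | ({[(1R)-2,6,6-trimethylcyclohex-2-en-1-yl]methoxy}methyl)benzene | CC1=CCCC(C)(C)[C@H]1COCc1ccccc1 | intermediate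
18 | [(1R)-2,6,6-trimethylcyclohex-2-en-1-yl]methanol | CC1=CCCC(C)(C)[C@H]1CO | intermediate
19 | (1R)-2,6,6-trimethylcyclohex-2-ene-1-carbaldehyde | CC1=CCCC(C)(C)[C@H]1C=O | intermediate
20 | triethyl (E)-3-methyl-4-phosphonocrotonate | CCOC(=O)/C=C(C)/CP(=O)(OCC)OCC | starting material
21 | lithium salt of the anion of 20 | [Li+].CCOC(=O)/C=C(C)/[CH-]P(=O)(OCC)OCC | intermediate (not isolated)
22 | ethyl (2E,4E)-3-methyl-5-[(1R)-2,6,6-trimethylcyclohex-2-en-1-yl]penta-2,4-dienoate | CC1=CCCC(C)(C)[C@H]1/C=C/C(C)=C/C(=O)OCC | intermediate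
23 | (2E,4E)-3-methyl-5-[(1R)-2,6,6-trimethylcyclohex-2-en-1-yl]penta-2,4-dien-1-ol | CC1=CCCC(C)(C)[C@H]1/C=C/C(C)=C/CO | intermediate
24 | C15 phosphonium bromide from 23 | CC1=CCCC(C)(C)[C@H]1/C=C/C(C)=C/C[P+](c1ccccc1)(c1ccccc1)c1ccccc1.[Br-] | intermediate
25 | (2E,4E,6E)-2,7-dimethylocta-2,4,6-trienedial | O=C/C(C)=C/C=C/C=C(C)/C=O | starting material
26 | ylide of 24 | CC1=CCCC(C)(C)[C@H]1/C=C/C(C)=C/C=P(c1ccccc1)(c1ccccc1)c1ccccc1 | intermediate (not isolated)
27 | (2E,4E,6E,8E,10E,12E)-2,7,11-trimethyl-13-[(1R)-2,6,6-trimethylcyclohex-2-en-1-yl]trideca-2,4,6,8,10,12-hexaenal | CC1=CCCC(C)(C)[C@H]1/C=C/C(C)=C/C=C/C(C)=C/C=C/C=C(C)/C=O | intermediate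
28 | corresponding hexaen-1-ol | CC1=CCCC(C)(C)[C@H]1/C=C/C(C)=C/C=C/C(C)=C/C=C/C=C(C)/CO | intermediate
29 | C25 phosphonium bromide from 28 | CC1=CCCC(C)(C)[C@H]1/C=C/C(C)=C/C=C/C(C)=C/C=C/C=C(C)/C[P+](c1ccccc1)(c1ccccc1)c1ccccc1.[Br-] | intermediate
30 | 2,6,6-trimethylcyclohex-1-ene-1-carbaldehyde | CC1=C(C=O)C(C)(C)CCC1 | starting material
31 | (2,6,6-trimethylcyclohex-1-en-1-yl)methanol | CC1=C(CO)C(C)(C)CCC1 | intermediate
32 | [(1R,6R)-2,2,6-trimethyl-7-oxabicyclo[4.1.0]heptan-1-yl]methanol | OC[C@@]12O[C@]1(C)CCCC2(C)C | intermediate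
33 | (1S,6R)-2,2,6-trimethyl-7-oxabicyclo[4.1.0]heptane-1-carbaldehyde | O=C[C@@]12O[C@]1(C)CCCC2(C)C | intermediate
34 | sodium salt of the anion of 20 | [Na+].CCOC(=O)/C=C(C)/[CH-]P(=O)(OCC)OCC | intermediate (not isolated)
35 | ethyl (2E,4E)-3-methyl-5-[(1S,6R)-2,2,6-trimethyl-7-oxabicyclo[4.1.0]heptan-1-yl]penta-2,4-dienoate | CCOC(=O)/C=C(C)/C=C/[C@@]12O[C@]1(C)CCCC2(C)C | intermediate
36 | (2E,4E)-3-methyl-5-[(1S,6R)-2,2,6-trimethyl-7-oxabicyclo[4.1.0]heptan-1-yl]penta-2,4-dien-1-ol | OC/C=C(C)/C=C/[C@@]12O[C@]1(C)CCCC2(C)C | intermediate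
37 | (2E,4E)-3-methyl-5-[(1S,6R)-2,2,6-trimethyl-7-oxabicyclo[4.1.0]heptan-1-yl]penta-2,4-dienal | O=C/C=C(C)/C=C/[C@@]12O[C@]1(C)CCCC2(C)C | intermediate
38 | ylide of 29 | CC1=CCCC(C)(C)[C@H]1/C=C/C(C)=C/C=C/C(C)=C/C=C/C=C(C)/C=P(c1ccccc1)(c1ccccc1)c1ccccc1 | intermediate (not isolated)
39 | (5R,6S,6′R)-5,6-epoxy-5,6-dihydro-β,ε-carotene | CC1=CCCC(C)(C)[C@H]1/C=C/C(C)=C/C=C/C(C)=C/C=C/C=C(C)/C=C/C=C(C)/C=C/[C@@]12O[C@]1(C)CCCC2(C)C | target

**Summary**
Total step count: 23. Longest linear sequence: 17 steps (steps 1–16, then step 23).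

**Steps most likely to fail**

Step 7. The boat-like transition state may not be reached because the gem-dimethyl group next to the ketene acetal carbon crowds the incoming vinyl carbon; the silyl ketene acetal would then lose the tertiary allylic carboxylate by elimination instead of rearranging. The fallback closes the ring by olefin metathesis and sets out from hydroxy ketone 10. Wittig methylenation (Ph3PCH3Br, KOt-Bu, THF) should give (4S)-4-[(benzyloxy)methyl]-3,3,5-trimethylhex-5-en-1-ol F1. Iodination (I2, PPh3, imidazole, CH2Cl2) should give (3S)-3-[(benzyloxy)methyl]-6-iodo-2,4,4-trimethylhex-1-ene F2. Copper-catalysed coupling with CH2=CHMgBr (CuI cat., THF, −20 °C) should give (3S)-3-[(benzyloxy)methyl]-2,4,4-trimethylocta-1,7-diene F3. Ring-closing metathesis with the second-generation Grubbs catalyst (CH2Cl2, 40 °C) then forms the ring at C4′=C5′ with loss of ethene and returns to the route at benzyl ether 17.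

Step 2. C-alkylation at the enolate carbon next to the quaternary centre may be slower than decomposition of the chloromethyl ether, so conversion stalls or selectivity erodes. The fallback sets out from imide 4 and splits the event in two. A titanium-enolate aldol addition to formaldehyde (TiCl4, i-Pr2NEt, s-trioxane, CH2Cl2, 0 °C) uses the smallest possible electrophile on the same enolate face and should give (R)-4-benzyl-3-[(S)-2-(hydroxymethyl)-3,3-dimethylpent-4-enoyl]oxazolidin-2-one F4. Acid-catalysed O-benzylation with benzyl 2,2,2-trichloroacetimidate (TfOH cat., CH2Cl2/cyclohexane), which avoids base and hence retro-aldol or β-elimination, returns to the route at 6.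

Step 11. Aldehyde 19 may enolise towards the dienolate before it is olefinated, which would erode the C6′ configuration or move the ring alkene into conjugation. The fallback avoids the aldehyde and sets out from alcohol 18. Mitsunobu thioetherification with 1-phenyl-1H-tetrazole-5-thiol (PPh3, DIAD, THF) should give 1-phenyl-5-({[(1R)-2,6,6-trimethylcyclohex-2-en-1-yl]methyl}sulfanyl)-1H-tetrazole F5. Molybdate-catalysed oxidation ((NH4)6Mo7O24, H2O2, EtOH) should give 1-phenyl-5-({[(1R)-2,6,6-trimethylcyclohex-2-en-1-yl]methyl}sulfonyl)-1H-tetrazole F6. Julia–Kocienski olefination (KN(SiMe3)2, THF, −78 °C) with commercial ethyl (2E)-3-methyl-4-oxobut-2-enoate then forms C7′=C8′ and returns to the route at ester 22. The carbanion now sits on C7′, so the stereocentre cannot enolise.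

**Further compounds**
F1 | step 7 | (4S)-4-[(benzyloxy)methyl]-3,3,5-trimethylhex-5-en-1-ol | C=C(C)[C@H](COCc1ccccc1)C(C)(C)CCO
F2 | step 7 | (3S)-3-[(benzyloxy)methyl]-6-iodo-2,4,4-trimethylhex-1-ene | C=C(C)[C@H](COCc1ccccc1)C(C)(C)CCI
F3 | step 7 | (3S)-3-[(benzyloxy)methyl]-2,4,4-trimethylocta-1,7-diene | C=C(C)[C@H](COCc1ccccc1)C(C)(C)CCC=C
F4 | step 2 | (R)-4-benzyl-3-[(S)-2-(hydroxymethyl)-3,3-dimethylpent-4-enoyl]oxazolidin-2-one | C=CC(C)(C)[C@@H](CO)C(=O)N1[C@H](Cc2ccccc2)COC1=O
F5 | step 11 | 1-phenyl-5-({[(1R)-2,6,6-trimethylcyclohex-2-en-1-yl]methyl}sulfanyl)-1H-tetrazole | CC1=CCCC(C)(C)[C@H]1CSc1nnnn1-c1ccccc1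
F6 | step 11 | 1-phenyl-5-({[(1R)-2,6,6-trimethylcyclohex-2-en-1-yl]methyl}sulfonyl)-1H-tetrazole | CC1=CCCC(C)(C)[C@H]1CS(=O)(=O)c1nnnn1-c1ccccc1
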